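## Retrosynthetic overview

1. Feature: on the lactone ring (O1, C2 carbonyl, C3 carbinol, C4, C5 methylene) the atoms O3 (hydroxyl oxygen on C3), C3, C4 and C5 are a β-hydroxy acid once C5 is raised to the acid level. C3 and C4 are then the β- and α-carbons of a 2-tert-butyl-1,3-dioxin-4-one that already carries the guaiacylmethyl group, with O3 as a ring oxygen.
2. Key disconnections: C2–C3 (vinyl from (CH2=CH)2CuLi; the vinyl carbon is the future C2) and C4–C7 (C7 = veratryl CH2, from 3,4-dimethoxybenzyl bromide), both made in one flask on the enantiopure dioxinone, whose acetal carbon relays chirality to C3 and C4.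
3. Dioxinone ⇐ cis-dioxanone (selenoxide elimination) ⇐ (S)-β-hydroxy acid + pivalaldehyde ⇐ Noyori hydrogenation ⇐ β-keto ester ⇐ O-benzylhomovanillic acid + Meldrum's acid.
4. After the key step: LiAlH4 opens the dioxanone (C5 to CH2OH, O3 freed), ozonolysis turns the vinyl group into the C2 aldehyde, which closes onto the C5 oxygen, oxidation gives the lactone and hydrogenolysis frees the phenol.
5. Ring order: the 1,3-dioxanone ring (auxiliary, closed in step 5, opened in step 9), then the lactone ring (closed as lactol in step 10, oxidised in step 11); the key step closes no ring.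

Key step: step 8

Remark on the chemistry: the lithium cuprate (from CH2=CHLi) is used, not a magnesium cuprate, because only a lithium enolate is expected to be benzylated at −78 °C before β-elimination sets in. Atom numbers C2–C5, O3 and C7 refer to the lactone as defined in line 1.

## Route

Step 1
Reactants: 1 homovanillic acid
Product: 2 (4-benzyloxy-3-methoxyphenyl)acetic acid
Conditions: BnBr, NaOH, EtOH/H2O, reflux; then HCl (aq)
Reagents that add atoms: benzyl bromide BrCc1ccccc1
Why: Williamson ether synthesis on the dianion: the phenoxide is far more nucleophilic than the carboxylate and any benzyl ester that forms is saponified by the excess hydroxide, so acidification should give only the O-benzyl acid.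

Step 2
Reactants: 2 (4-benzyloxy-3-methoxyphenyl)acetic acid, 3 Meldrum's acid
Product: 5 methyl 4-(4-benzyloxy-3-methoxyphenyl)-3-oxobutanoate, via acyl Meldrum's acid 4 (not isolated)
Conditions: DCC, DMAP, CH2Cl2, 0 °C → rt; then MeOH, reflux
Reagents that add atoms: methanol CO
Why: Carbodiimide/DMAP C-acylation of Meldrum's acid followed by methanolysis of 4, which loses acetone and CO2, is the standard two-carbon homologation of an acid to its β-keto ester.

Step 3
Reactants: 5 methyl 4-(4-benzyloxy-3-methoxyphenyl)-3-oxobutanoate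
Product: 6 methyl (S)-4-(4-benzyloxy-3-methoxyphenyl)-3-hydroxybutanoate
Conditions: H2 (50 atm), RuCl2[(S)-BINAP] (cat.), MeOH, 50 °C
Reagents that add atoms: none
Why: Noyori asymmetric hydrogenation of a β-keto ester: the ester carbonyl chelates ruthenium and the (S)-BINAP ligand directs hydride to the ketone face that gives the (S)-carbinol, while the aryl benzyl ether is inert to this homogeneous catalyst.

Step 4
Reactants: 6 methyl (S)-4-(4-benzyloxy-3-methoxyphenyl)-3-hydroxybutanoate
Product: 7 (S)-4-(4-benzyloxy-3-methoxyphenyl)-3-hydroxybutanoic acid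
Conditions: LiOH, THF/H2O, 0 °C → rt; then HCl (aq) to pH 3
Reagents that add atoms: lithium hydroxide [Li+].[OH-]
Why: Ester saponification with LiOH at or below room temperature is mild enough to avoid dehydration of the β-hydroxy acid, and the stereocentre is not touched.

Step 5
Reactants: 7 (S)-4-(4-benzyloxy-3-methoxyphenyl)-3-hydroxybutanoic acid, 8 pivalaldehyde
Product: 10 (2S,6S)-6-(4-benzyloxy-3-methoxybenzyl)-2-tert-butyl-1,3-dioxan-4-one, via bis(trimethylsilyl) derivative 9 (not isolated)
Conditions: Me3SiCl, Et3N, CH2Cl2, 0 °C → rt, filter; then t-BuCHO, Me3SiOTf (cat.), CH2Cl2, −78 °C; pyridine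
Reagents that add atoms: none
Why: Me3SiOTf-catalysed silyl-transfer acetalisation of the bis-silylated hydroxy acid closes the 1,3-dioxan-4-one at −78 °C, the existing C6 centre setting the new acetal centre so that tert-butyl and the arylmethyl group are both equatorial (cis), and the low temperature keeps the oxocarbenium ion from attacking the electron-rich arene (oxa-Pictet–Spengler pathway); the cis isomer is purified by crystallisation because any trans isomer would lead to the enantiomeric dioxinone.

Step 6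
Reactants: 10 (2S,6S)-6-(4-benzyloxy-3-methoxybenzyl)-2-tert-butyl-1,3-dioxan-4-one
Product: 13 (S)-6-(4-benzyloxy-3-methoxybenzyl)-2-tert-butyl-4H-1,3-dioxin-4-one, via 5-phenylselanyl dioxanone 11 (not isolated), via selenoxide 12 (not isolated)
Conditions: LiN(i-Pr)2, THF, −78 °C; PhSeBr; then H2O2 (30 %), pyridine, CH2Cl2, 0 °C → rt
Reagents that add atoms: none
Why: α-Selenenylation of the ester enolate (selenium enters trans to the C6 substituent) and selenoxide syn-elimination toward H6, the only β-hydrogen and cis to selenium, introduce the C5=C6 bond; C6 is deliberately lost as a stereocentre and the acetal carbon now carries the chirality alone.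

Step 7
Reactants: 14 3,4-dimethoxybenzyl alcohol
Product: 15 3,4-dimethoxybenzyl bromide
Conditions: PBr3, Et2O, 0 °C; used freshly
Reagents that add atoms: phosphorus tribromide BrP(Br)Br
Why: PBr3 converts the electron-rich benzylic alcohol into the bromide by SN2 displacement of the phosphite ester; the bromide is used freshly because it does not store well.

Step 8
Reactants: 13 (S)-6-(4-benzyloxy-3-methoxybenzyl)-2-tert-butyl-4H-1,3-dioxin-4-one, 15 3,4-dimethoxybenzyl bromide, 16 tetravinylstannane
Product: 18 (2S,5R,6R)-6-(4-benzyloxy-3-methoxybenzyl)-2-tert-butyl-5-(3,4-dimethoxybenzyl)-6-vinyl-1,3-dioxan-4-one, via lithium dioxin-4-olate 17 (not isolated)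
Conditions: 16 (slight excess), MeLi, Et2O, 0 °C; CuI, THF/Et2O, −40 °C; 13, −78 → −40 °C; then DMPU, 15 (excess), −78 → −50 °C; NH4Cl (aq)
Reagents that add atoms: none
Why: Proposed new method: the Gilman reagent (CH2=CH)2CuLi forms a π-complex with the C5=C6 bond of 13 and, through a trivalent-copper β-adduct and reductive elimination, delivers vinyl to C6 (bond C2–C3 of the target), and the lithium enolate 17 so formed is C-benzylated by 15 in an SN2 step (bond C4–C7) in the same flask, a combination not yet shown on 1,3-dioxin-4-ones. The closest known reaction types are cuprate conjugate addition to enantiopure 2-tert-butyl-1,3-dioxin-4-ones, alkylation of amide-generated 1,3-dioxan-4-one enolates, and conjugate addition–enolate alkylation (three-component coupling) of cyclic enones and butenolides. No ring is closed; the dioxanone ring is carried through unchanged. C6 is controlled by the acetal carbon: tert-butyl sits equatorial and the cuprate enters from the opposite face, so vinyl becomes axial and trans to tert-butyl. C5 is controlled by that axial vinyl group: the bromide approaches the enolate anti to it through a chair-like transition state, placing the veratrylmethyl group axial, trans to vinyl and cis to the guaiacylmethyl group, which should also be the more stable C5 epimer because it has only one gauche contact at C6. The step needs 1,4-addition over deprotonation of the doubly activated benzylic CH2 of 13 and C-alkylation over β-elimination of the enolate; the low basicity of the cuprate, the temperature of −78 °C, DMPU and the high SN2 reactivity of the benzylic bromide should secure both.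

Step 9
Reactants: 18 (2S,5R,6R)-6-(4-benzyloxy-3-methoxybenzyl)-2-tert-butyl-5-(3,4-dimethoxybenzyl)-6-vinyl-1,3-dioxan-4-one
Product: 19 (2S,3R)-3-(4-benzyloxy-3-methoxybenzyl)-2-(3,4-dimethoxybenzyl)pent-4-ene-1,3-diol
Conditions: LiAlH4, THF, 0 °C → rt; then H2O, NaOH (aq)
Reagents that add atoms: none
Why: LiAlH4 reduction of the acylal carbonyl gives the C5 primary alcohol, and the released hemiacetal alkoxide collapses to the tertiary alkoxide (O3) and pivalaldehyde, which is reduced to neopentyl alcohol; neither stereocentre is involved.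

Step 10
Reactants: 19 (2S,3R)-3-(4-benzyloxy-3-methoxybenzyl)-2-(3,4-dimethoxybenzyl)pent-4-ene-1,3-diol
Product: 21 (3S,4S)-3-(4-benzyloxy-3-methoxybenzyl)-4-(3,4-dimethoxybenzyl)oxolane-2,3-diol (anomer mixture), via α-hydroxy aldehyde 20 (not isolated)
Conditions: O3, CH2Cl2/MeOH (4:1), Sudan Red 7B, −78 °C; then Me2S, −78 °C → rt
Reagents that add atoms: ozone [O-][O+]=O
Why: Ozonolysis with reductive work-up cleaves the monosubstituted alkene faster than the alkoxyarenes (the dye marks the end point), and the α-hydroxy aldehyde 20 closes with the C5 hydroxyl to the five-membered lactol (5-exo-trig hemiacetalisation, anomeric mixture of no consequence); ozone is chosen over OsO4–NaIO4 because periodate would go on to cleave the α-hydroxy aldehyde and the lactol between C2 and C3.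

Step 11
Reactants: 21 (3S,4S)-3-(4-benzyloxy-3-methoxybenzyl)-4-(3,4-dimethoxybenzyl)oxolane-2,3-diol
Product: 22 (3S,4S)-3-(4-benzyloxy-3-methoxybenzyl)-4-(3,4-dimethoxybenzyl)-3-hydroxyoxolan-2-one
Conditions: I2, CaCO3, MeOH/H2O (9:1), rt
Reagents that add atoms: none
Why: Hypoiodite oxidation of the lactol (iodine with a carbonate buffer) removes the anomeric hydrogen to give the lactone without touching the tertiary alcohol or the fully etherified arenes, and it erases the anomeric centre.

Step 12
Reactants: 22 (3S,4S)-3-(4-benzyloxy-3-methoxybenzyl)-4-(3,4-dimethoxybenzyl)-3-hydroxyoxolan-2-one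
Product: 23 trachelogenin
Conditions: H2 (1 atm), Pd/C (10 %), EtOAc/EtOH, rt
Reagents that add atoms: none
Why: Hydrogenolysis of the benzyl aryl ether over Pd/C leaves the lactone, the tertiary non-benzylic alcohol and the methyl ethers untouched.

## Compound list

1 | homovanillic acid (4-hydroxy-3-methoxyphenylacetic acid) | COc1cc(CC(=O)O)ccc1O | starting material
2 | (4-benzyloxy-3-methoxyphenyl)acetic acid | COc1cc(CC(=O)O)ccc1OCc1ccccc1 | intermediate
3 | Meldrum's acid (2,2-dimethyl-1,3-dioxane-4,6-dione) | CC1(C)OC(=O)CC(=O)O1 | starting material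
4 | 5-[2-(4-benzyloxy-3-methoxyphenyl)-1-hydroxyethylidene]-2,2-dimethyl-1,3-dioxane-4,6-dione (acyl Meldrum's acid, enol form) | COc1cc(CC(O)=C2C(=O)OC(C)(C)OC2=O)ccc1OCc1ccccc1 | intermediate
5 | methyl 4-(4-benzyloxy-3-methoxyphenyl)-3-oxobutanoate | COC(=O)CC(=O)Cc1ccc(OCc2ccccc2)c(OC)c1 | intermediate
6 | methyl (S)-4-(4-benzyloxy-3-methoxyphenyl)-3-hydroxybutanoate | COC(=O)C[C@@H](O)Cc1ccc(OCc2ccccc2)c(OC)c1 | intermediate
7 | (S)-4-(4-benzyloxy-3-methoxyphenyl)-3-hydroxybutanoic acid | OC(=O)C[C@@H](O)Cc1ccc(OCc2ccccc2)c(OC)c1 | intermediate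
8 | pivalaldehyde (2,2-dimethylpropanal) | CC(C)(C)C=O | starting material
9 | trimethylsilyl (S)-4-(4-benzyloxy-3-methoxyphenyl)-3-(trimethylsilyloxy)butanoate | C[Si](C)(C)OC(=O)C[C@@H](O[Si](C)(C)C)Cc1ccc(OCc2ccccc2)c(OC)c1 | intermediate
10 | (2S,6S)-6-(4-benzyloxy-3-methoxybenzyl)-2-tert-butyl-1,3-dioxan-4-one (cis) | O=C1C[C@H](Cc2ccc(OCc3ccccc3)c(OC)c2)O[C@H](C(C)(C)C)O1 | intermediate
11 | (2S,5S,6S)-6-(4-benzyloxy-3-methoxybenzyl)-2-tert-butyl-5-(phenylselanyl)-1,3-dioxan-4-one | O=C1[C@@H]([Se]c2ccccc2)[C@H](Cc2ccc(OCc3ccccc3)c(OC)c2)O[C@H](C(C)(C)C)O1 | intermediate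
12 | (2S,5S,6S)-6-(4-benzyloxy-3-methoxybenzyl)-2-tert-butyl-5-(phenylseleninyl)-1,3-dioxan-4-one (selenoxide, selenium configuration undefined) | O=C1[C@@H]([Se](=O)c2ccccc2)[C@H](Cc2ccc(OCc3ccccc3)c(OC)c2)O[C@H](C(C)(C)C)O1 | intermediate
13 | (S)-6-(4-benzyloxy-3-methoxybenzyl)-2-tert-butyl-4H-1,3-dioxin-4-one | O=C1C=C(Cc2ccc(OCc3ccccc3)c(OC)c2)O[C@H](C(C)(C)C)O1 | intermediate
14 | 3,4-dimethoxybenzyl alcohol | COc1ccc(CO)cc1OC | starting material
15 | 3,4-dimethoxybenzyl bromide | COc1ccc(CBr)cc1OC | intermediate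
16 | tetravinylstannane | C=C[Sn](C=C)(C=C)C=C | starting material
17 | lithium (2S,6R)-6-(4-benzyloxy-3-methoxybenzyl)-2-tert-butyl-6-vinyl-6H-1,3-dioxin-4-olate | C=C[C@@]1(Cc2ccc(OCc3ccccc3)c(OC)c2)O[C@H](C(C)(C)C)OC(O[Li])=C1 | intermediate
18 | (2S,5R,6R)-6-(4-benzyloxy-3-methoxybenzyl)-2-tert-butyl-5-(3,4-dimethoxybenzyl)-6-vinyl-1,3-dioxan-4-one | C=C[C@@]1(Cc2ccc(OCc3ccccc3)c(OC)c2)O[C@H](C(C)(C)C)OC(=O)[C@@H]1Cc1ccc(OC)c(OC)c1 | intermediate
19 | (2S,3R)-3-(4-benzyloxy-3-methoxybenzyl)-2-(3,4-dimethoxybenzyl)pent-4-ene-1,3-diol | C=C[C@](O)(Cc1ccc(OCc2ccccc2)c(OC)c1)[C@H](CO)Cc1ccc(OC)c(OC)c1 | intermediate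
20 | (2S,3S)-2-(4-benzyloxy-3-methoxybenzyl)-3-(3,4-dimethoxybenzyl)-2,4-dihydroxybutanal | O=C[C@](O)(Cc1ccc(OCc2ccccc2)c(OC)c1)[C@H](CO)Cc1ccc(OC)c(OC)c1 | intermediate
21 | (3S,4S)-3-(4-benzyloxy-3-methoxybenzyl)-4-(3,4-dimethoxybenzyl)oxolane-2,3-diol (lactol, anomer mixture) | COc1cc(C[C@@]2(O)C(O)OC[C@@H]2Cc2ccc(OC)c(OC)c2)ccc1OCc1ccccc1 | intermediate
22 | (3S,4S)-3-(4-benzyloxy-3-methoxybenzyl)-4-(3,4-dimethoxybenzyl)-3-hydroxyoxolan-2-one (O-benzyltrachelogenin) | COc1cc(C[C@@]2(O)C(=O)OC[C@@H]2Cc2ccc(OC)c(OC)c2)ccc1OCc1ccccc1 | intermediate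
23 | trachelogenin, (3S,4S)-4-(3,4-dimethoxybenzyl)-3-hydroxy-3-(4-hydroxy-3-methoxybenzyl)oxolan-2-one | COc1cc(C[C@@]2(O)C(=O)OC[C@@H]2Cc2ccc(OC)c(OC)c2)ccc1O | target

## Step count and risks

Total step count: 12. Longest linear sequence: 11 steps (steps 1–6 and 8–12, from homovanillic acid); step 7 is a one-step side branch.

Steps most likely to fail:

1. Step 8 (carries the label). The copper-containing enolate aggregate may be benzylated too slowly at −78 °C, so that β-elimination of the enolate (ring opening with loss of pivalaldehyde) or consumption of the bromide by leftover cuprate takes over; benzylation may also lack facial selectivity at C5. Fallback, known chemistry, from 13 back to 18: the two bond formations would be separated. Addition of (CH2=CH)2CuLi to 13 in Et2O/THF at −78 °C (with Me3SiCl acceleration if needed, since the adduct is protonated anyway) and NH4Cl quench should give (2S,6S)-6-(4-benzyloxy-3-methoxybenzyl)-2-tert-butyl-6-vinyl-1,3-dioxan-4-one F1, which is isolated free of copper. LiN(i-Pr)2 in THF at −78 °C would then regenerate 17 as a pure lithium enolate, and 15 with DMPU would give 18 by the documented alkylation of a dioxanone enolate. If benzylation entered syn to the vinyl group, the product would be (2S,5S,6R)-6-(4-benzyloxy-3-methoxybenzyl)-2-tert-butyl-5-(3,4-dimethoxybenzyl)-6-vinyl-1,3-dioxan-4-one F2; this would be re-enolised with LiN(i-Pr)2 at −78 °C and protonated, the proton now taking that same face, which inverts C5 and returns 18.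

2. Step 6. The dioxanone enolate may undergo β-elimination before selenium is transferred, or the new C5=C6 bond may drift to the exocyclic, arene-conjugated position through γ-deprotonation during oxidation and work-up. Fallback from 4 (with 8) back to 13: crude 4 would be heated with pivalaldehyde 8 in toluene at about 90 °C. Loss of acetone and CO2 gives 4-(4-benzyloxy-3-methoxyphenyl)-3-oxobut-1-en-1-one F3 (the acylketene), which is trapped by the aldehyde C=O in a [4+2] cycloaddition to racemic 6-(4-benzyloxy-3-methoxybenzyl)-2-tert-butyl-4H-1,3-dioxin-4-one F4. Preparative HPLC on a cellulose-based chiral stationary phase would separate the enantiomers, the (S)-enantiomer being 13. This path also bypasses steps 3–5.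

3. Step 10. Ozone may attack the two electron-rich alkoxyarenes before the hindered vinyl group is consumed, and the α-hydroxy aldehyde may fragment with loss of C2. Fallback from 19 back to 22: 2,2-dimethoxypropane with PPTS in CH2Cl2 would give (4R,5S)-4-(4-benzyloxy-3-methoxybenzyl)-5-(3,4-dimethoxybenzyl)-2,2-dimethyl-4-vinyl-1,3-dioxane F5. With O3 masked, Lemieux–Johnson cleavage (OsO4 cat., NaIO4, 2,6-lutidine, dioxane/H2O) can no longer over-cleave and should give (4S,5S)-4-(4-benzyloxy-3-methoxybenzyl)-5-(3,4-dimethoxybenzyl)-2,2-dimethyl-1,3-dioxane-4-carbaldehyde F6. Pinnick oxidation (NaClO2, NaH2PO4, 2-methyl-2-butene, t-BuOH/H2O) would give (4S,5S)-4-(4-benzyloxy-3-methoxybenzyl)-5-(3,4-dimethoxybenzyl)-2,2-dimethyl-1,3-dioxane-4-carboxylic acid F7. TsOH in wet THF would then remove the acetonide with concomitant γ-lactonisation to 22. This path avoids ozone and also bypasses lactol 21 and step 11.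

Further compounds

F1 | step 8 | (2S,6S)-6-(4-benzyloxy-3-methoxybenzyl)-2-tert-butyl-6-vinyl-1,3-dioxan-4-one | C=C[C@@]1(Cc2ccc(OCc3ccccc3)c(OC)c2)O[C@H](C(C)(C)C)OC(=O)C1
F2 | step 8 | (2S,5S,6R)-6-(4-benzyloxy-3-methoxybenzyl)-2-tert-butyl-5-(3,4-dimethoxybenzyl)-6-vinyl-1,3-dioxan-4-one | C=C[C@@]1(Cc2ccc(OCc3ccccc3)c(OC)c2)O[C@H](C(C)(C)C)OC(=O)[C@H]1Cc1ccc(OC)c(OC)c1
F3 | step 6 | 4-(4-benzyloxy-3-methoxyphenyl)-3-oxobut-1-en-1-one | O=C=CC(=O)Cc1ccc(OCc2ccccc2)c(OC)c1
F4 | step 6 | racemic 6-(4-benzyloxy-3-methoxybenzyl)-2-tert-butyl-4H-1,3-dioxin-4-one | O=C1C=C(Cc2ccc(OCc3ccccc3)c(OC)c2)OC(C(C)(C)C)O1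
F5 | step 10 | (4R,5S)-4-(4-benzyloxy-3-methoxybenzyl)-5-(3,4-dimethoxybenzyl)-2,2-dimethyl-4-vinyl-1,3-dioxane | C=C[C@@]1(Cc2ccc(OCc3ccccc3)c(OC)c2)OC(C)(C)OC[C@@H]1Cc1ccc(OC)c(OC)c1
F6 | step 10 | (4S,5S)-4-(4-benzyloxy-3-methoxybenzyl)-5-(3,4-dimethoxybenzyl)-2,2-dimethyl-1,3-dioxane-4-carbaldehyde | O=C[C@@]1(Cc2ccc(OCc3ccccc3)c(OC)c2)OC(C)(C)OC[C@@H]1Cc1ccc(OC)c(OC)c1
F7 | step 10 | (4S,5S)-4-(4-benzyloxy-3-methoxybenzyl)-5-(3,4-dimethoxybenzyl)-2,2-dimethyl-1,3-dioxane-4-carboxylic acid | OC(=O)[C@@]1(Cc2ccc(OCc3ccccc3)c(OC)c2)OC(C)(C)OC[C@@H]1Cc1ccc(OC)c(OC)c1
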